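The data are calculated with made-up constants, and the scatter is random.

At 8.0 min, which is there more of in this flask, trapped intermediate or target, and how does that stand at 6.0 s?

| flask | substrate | partner | capture agent | free catalyst | second catalyst | remark | time |
|---|---|---|---|---|---|---|---|
| eta | 0.020 M | 0.030 M | 2 mM | 42 µM | 10 µM | run made earlier |  |
| epsilon | 0.020 M | 0.030 M | 2 mM | 42 µM | 40 µM | run made earlier |  |
| flask | 0.020 M | 0.0300 M | 2.00 mM | 42 µM | 20 µM |  | 8.0 min |

| run | time / min | trapped intermediate / % | target / % |
|---|---|---|---|
| eta | 1.33 | 10.0 | 40.6 |
| eta | 3.00 | 8.6 | 64.1 |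
| eta | 6.00 | 9.3 | 79.6 |
| eta | 10.0 | 10.4 | 80.8 |
| epsilon | 2.50 | 10.4 | 84.7 |
| epsilon | 5.00 | 11.3 | 87.1 |
| epsilon | 8.00 | 9.9 | 85.8 |
| epsilon | 10.0 | 10.5 | 85.4 |

(scatter of a reading: 1 percentage point)

- ratio of trapped intermediate to target at 6.0 s
- ratio of trapped intermediate to target at 8.0 min
- which of trapped intermediate and target there is more of at 8.0 min



Capture agent is charged in the smaller amount, so I write its balance: it is the limiting reagent of the capture. If each capture agent takes one substrate, the capture share, the fraction of the substrate charged that the capture agent charged can hold, is 10.0%. Both earlier runs read trapped intermediate between 8.6% and 11.3%, around that share.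

Is one number enough? It leaves 90.0% for target, but the mean of the epsilon target readings is 85.8%, which is lower. So in the epsilon run about 4.2 percentage points go elsewhere by these readings, and I need that read plateau too:

ratio at the end = capture share / target plateau = 0.117

The eta run, with less second catalyst than this flask, stands at 80.8% at 10.0 min. Taken as the plateau, that reading gives 0.124, so I expect this flask's ratio between the two values, with target ahead. For 6.0 s the share gives a ceiling on trapped intermediate and no time, and the earliest reading stands at 1.33 min.

The forecast gives 0.118 at 8.0 min, with target ahead, and 1.2 at 6.0 s, “so the ratio is about 1.2, very uncertain”.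

The flask gives 0.117 at 8.0 min, with target ahead at 85.3% against 10.0%. At 6.0 s it gives 1.57, and the two species stand level at 0.193 min.

    substrate + free catalyst ⇌ free catalyst + open intermediate (K = 2.10, k = 1700 M⁻¹ s⁻¹)
    second catalyst + open intermediate ⇌ catalyst intermediate (K = 45.0 M⁻¹, k = 3.40 × 10⁵ M⁻¹ s⁻¹)
    partner + catalyst intermediate → second catalyst + target (k = 1700 M⁻¹ s⁻¹)
    open intermediate + capture agent → trapped intermediate (k = 43.0 M⁻¹ s⁻¹)
    substrate + partner → uncatalysed product (k = 0.0680 M⁻¹ s⁻¹)

The forecast and the flask part at 6.0 s, so the sample to watch comes before 0.193 min. At 8.0 min this flask holds 10.0% trapped intermediate, with 0% of the capture agent left. The neighbouring flask with 0.080 M substrate has a capture share of 2.50%, and it holds 2.50% trapped intermediate. Its ratio at 8.0 min is 0.0737, with target at 33.9%, partner at 0% of its charge and open intermediate at 40.6%.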